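**Plan**
- Retrosynthesis: cut the O3–angeloyl bond and C13=C14 (olefination), then C4–C18 (enolate alkylation), then C1–C2 and C9–C10 together, which opens ring A and ring B at once to an acyclic β-keto ester; C4–C5 is cut last (Ireland–Claisen retron).
- Forward: (E)-geranylacetone supplies C1, C5–C13, C16, C17 and C20 (its (E)-terminal methyl becomes C1); propanoate adds C3, C4, C19 and malonate adds C2; ring A (C1–C2) and then ring B (C9–C10) form in one oxidative radical cascade; C18, C14/C15 and the angelate follow.
- Enabling feature: C3 bears oxygen and C2 is an unsubstituted CH2, so C2 can become a 1,3-dicarbonyl radical; C1 and C20 both sit on C10 (a latent isopropenyl group with C1 as its CH2 end), followed by the C8(C17)=C9 isoprene unit. Rings A and B can therefore be zipped from C2 towards C8, the reverse of the usual polyene folding.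
- Stereochemistry: C5 from an enantioselective boron-enolate Ireland–Claisen rearrangement; C10 and C9 relayed from C5 in the cascade; C4 by alkylation anti to the C10 methyl; C3 by thermodynamic reduction; 13E from the olefination; the angelate Z geometry from angelic acid.

Key step: step 6

Remarks and assumptions
- Atom numbers are those of the labdane skeleton: ring A = C1–C5, C10; ring B = C5–C10; C17 = exocyclic CH2 on C8; C11–C16 = side chain on C9 (C16 = methyl on C13); C18 = CH2OH on C4; C19 = methyl on C4; C20 = methyl on C10. The target is (3R,4S,5S,9R,10S).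
- (E)-Geranylacetone is assumed to be bought as the single (E) isomer.
- The boron controller in step 4 is written as its (R,R) form; the sense of induction on this 2-methylallyl ester is assumed by analogy with simple (E)-allylic propanoates, and the (S,S) form is used without other change if the sense proves opposite.
- The C4 configuration in 6–9 (and C2 in 9 and 10) is of no consequence, because C4 is planarised in step 7 and C2 loses its ester in step 8. Only diastereomerically pure 6 must be carried on, since its C5 epimer would end as the enantiomeric series once C4 is erased.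

**Route**

Step 1
Reactants: 1 (E)-geranylacetone
Product: 2 2-[(3E)-4,8-dimethylnona-3,7-dien-1-yl]-2-methyl-1,3-dioxolane
Conditions: HOCH2CH2OH, pyridinium p-toluenesulfonate (cat.), benzene, reflux, Dean–Stark
Reagents that add atoms: ethylene glycol, OCCO
Why: Acid-catalysed ketalisation masks the methyl ketone, which would otherwise be enolised in steps 4 and 7 and reduced in step 9, while the trisubstituted alkenes tolerate the weak acid.

Step 2
Reactants: 2 geranylacetone ketal
Product: 3 (2E,6E)-2,6-dimethyl-9-(2-methyl-1,3-dioxolan-2-yl)nona-2,6-dien-1-ol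
Conditions: SeO2 (cat.), t-BuOOH, CH2Cl2, 0 °C → rt
Reagents that add atoms: tert-butyl hydroperoxide, CC(C)(C)OO (oxygen, relayed by SeO2, O=[Se]=O)
Why: SeO2 allylic oxidation (ene reaction then [2,3]-shift) should attack the (E)-methyl of the terminal, most accessible trisubstituted alkene, so the new CH2OH (future C1) lies trans to the chain.

Step 3
Reactants: 3 allylic alcohol
Product: 4 (2E,6E)-2,6-dimethyl-9-(2-methyl-1,3-dioxolan-2-yl)nona-2,6-dien-1-yl propanoate
Conditions: EtCOCl, pyridine, CH2Cl2, 0 °C
Reagents that add atoms: propanoyl chloride, CCC(=O)Cl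
Why: Simple O-acylation of the primary allylic alcohol installs the three carbons that become C3, C4 and C19.

Step 4
Reactants: 4 allylic propanoate
Product: 6 (2R,3R,6E)-2,6-dimethyl-9-(2-methyl-1,3-dioxolan-2-yl)-3-(prop-1-en-2-yl)non-6-enoic acid, via boron ketene acetal 5 (not isolated)
Conditions: (R,R)-2-bromo-4,5-diphenyl-1,3-bis[3,5-bis(trifluoromethyl)phenylsulfonyl]-1,3,2-diazaborolidine (from the (R,R)-bis-sulfonamide and BBr3), i-Pr2NEt, CH2Cl2, −78 °C, then −20 → 4 °C; H2O
Reagents that add atoms: none
Why: Enantioselective Ireland–Claisen rearrangement of the chiral boron ketene acetal through a chair transition state, in which the (E)-alkene places the C6 chain equatorial and the controller on boron selects the enolate face, should fix C5 (3R in 6) and turn the former (E)-methyl carbon into the CH2 terminus C1 of an isopropenyl group; the B–Br bond is consumed in the enolisation at −78 °C, so the ketal should survive.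

Step 5
Reactants: 6 acid
Product: 8 methyl (4R,5R,8E)-4,8-dimethyl-11-(2-methyl-1,3-dioxolan-2-yl)-3-oxo-5-(prop-1-en-2-yl)undec-8-enoate, via acyl imidazole 7 (not isolated)
Conditions: 1,1'-carbonyldiimidazole, THF, rt; then KO2CCH2CO2Me, MgCl2, Et3N, rt → 40 °C; aq. citric acid
Reagents that add atoms: potassium methyl malonate, COC(=O)CC(=O)[O-].[K+]
Why: C-acylation of the magnesium malonate by the acyl imidazole with loss of CO2 gives the β-keto ester under near-neutral conditions, adding C2 together with the ester that activates it.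

Step 6
Reactants: 8 acyclic β-keto ester
Product: 9 methyl 13,13-(ethylenedioxy)-3-oxo-14,15,18-trinor-ent-labd-8(17)-ene-2-carboxylate (trans-decalin, C4 methyl equatorial, C9 chain equatorial and cis to C20)
Conditions: Mn(OAc)3·2H2O (2.2 equiv), Cu(OAc)2·H2O (1 equiv), degassed EtOH, rt
Reagents that add atoms: none
Why: Trivalent manganese oxidises the enolate of the β-keto ester to the electrophilic C2 radical, which adds to the CH2 terminus C1 of the 1,1-disubstituted alkene (6-endo-trig, ring A, ketone inside the ring) and leaves a nucleophilic tertiary radical at C10; this adds to C9 of the (E)-trisubstituted alkene (6-endo-trig, ring B), and divalent copper captures the resulting tertiary C8 radical as a trivalent alkylcopper species that loses a β-hydrogen from the C17 methyl to give the exocyclic alkene. The closest known reaction type is the oxidative free-radical polyene cyclisation of unsaturated β-keto esters with Mn(OAc)3/Cu(OAc)2, run here from the C2 side of the ketone so that the chain closes from C1 towards C8. C10 is set relative to C5 because the C6 chain sits equatorial on the new chair of ring A and closes ring B through a chair transition state with the C10 methyl axial and anti to H5 (trans-decalin), and C9 is set by the (E) geometry of C8=C9, which puts C11 equatorial. C2 and C4 are epimerisable and of no consequence. The step needs 6-endo over 5-exo closure in both rings (secured by the fully substituted inner alkene carbons C10 and C8), cyclisation of the C10 radical faster than its oxidation (favoured by limiting Cu(OAc)2), and hydrogen loss from C17 and not from C7 or C9 (the usual preference of the copper-mediated elimination for the less substituted alkene).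

Step 7
Reactants: 9 bicyclic β-keto ester
Product: 10 methyl 18-benzyloxy-13,13-(ethylenedioxy)-3-oxo-14,15-dinor-ent-labd-8(17)-ene-2-carboxylate (C4: methyl axial and cis to C20, CH2OBn equatorial)
Conditions: LiN(i-Pr)2 (2.3 equiv), THF, −78 → 0 °C; then BnOCH2Cl, −78 → −20 °C
Reagents that add atoms: benzyl chloromethyl ether, ClCOCc1ccccc1
Why: γ-Alkylation of the β-keto ester dianion occurs at the more basic C4 carbanion and not at C2, and the electrophile should enter anti to the axial C10 methyl, so the new CH2O group becomes equatorial and the C4 methyl axial, as in the target.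

Step 8
Reactants: 10 alkylated β-keto ester
Product: 11 18-benzyloxy-13,13-(ethylenedioxy)-14,15-dinor-ent-labd-8(17)-en-3-one
Conditions: LiCl, H2O, DMSO, 150 °C
Reagents that add atoms: none
Why: Krapcho dealkoxycarbonylation removes the activating ester from C2 under neutral conditions that spare the ketal, the benzyl ether and the exocyclic alkene; C4 is quaternary and cannot epimerise.

Step 9
Reactants: 11 ketone
Product: 13 3,18-dihydroxy-14,15-dinor-ent-labd-8(17)-en-13-one, via diol ketal 12 (not isolated)
Conditions: Li, NH3(l), THF, t-BuOH, −78 → −33 °C; NH4Cl; then 1 M aq. HCl, THF, rt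
Reagents that add atoms: water, O
Why: Dissolving-metal reduction should give the thermodynamically favoured equatorial C3 alcohol and cleave the benzyl ether in the same operation without touching the isolated alkene; dilute acid then hydrolyses the ketal.

Step 10
Reactants: 13 keto diol
Product: 14 ethyl 3,18-dihydroxy-ent-labda-8(17),13E-dien-15-oate
Conditions: (EtO)2P(O)CH2CO2Et, NaH, THF, 0 → 50 °C; chromatographic removal of the minor 13Z isomer
Reagents that add atoms: triethyl phosphonoacetate, CCOC(=O)CP(=O)(OCC)OCC
Why: Horner–Wadsworth–Emmons olefination of the methyl ketone should favour the (13E)-enoate, and the stabilised phosphonate anion is too weakly basic to disturb the free hydroxy groups.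

Step 11
Reactants: 14 enoate
Product: 15 ent-labda-8(17),13E-diene-3,15,18-triol
Conditions: i-Bu2AlH, CH2Cl2, −78 → 0 °C; aq. Rochelle salt
Reagents that add atoms: none
Why: 1,2-Reduction of the conjugated ester by the aluminium hydride gives the (E)-allylic alcohol without touching either alkene.

Step 12
Reactants: 15 triol
Product: 16 15,18-bis(tert-butyldimethylsilyloxy)-ent-labda-8(17),13E-dien-3-ol
Conditions: t-BuMe2SiCl (2.2 equiv), imidazole, CH2Cl2, 0 °C
Reagents that add atoms: tert-butyldimethylsilyl chloride, CC(C)(C)[Si](C)(C)Cl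
Why: Silylation distinguishes the two primary hydroxy groups (C15 allylic, C18 neopentyl) from the secondary C3–OH, which is shielded by the quaternary C4.

Step 13
Reactants: 16 bis-silyl ether; 17 angelic acid
Product: 19 3-O-angeloyl-15,18-bis(tert-butyldimethylsilyloxy)-ent-labda-8(17),13E-diene, via mixed anhydride 18 (not isolated)
Conditions: 17, 2,4,6-Cl3C6H2COCl, Et3N, toluene, rt; then 16, 75 °C
Reagents that add atoms: none
Why: Yamaguchi-type esterification: the alcohol attacks the less hindered angeloyl carbonyl of the mixed anhydride, and without a nucleophilic catalyst no addition–elimination occurs at the β-carbon, so the (Z) geometry should be kept.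

Step 14
Reactants: 19 angelate bis-silyl ether
Product: 20 (3R,4S,5S,9R,10S)-3-angeloyloxy-ent-labda-8(17),13E-diene-15,18-diol (CNP0118197.1)
Conditions: HF·pyridine, pyridine/THF, 0 °C → rt
Reagents that add atoms: none
Why: Fluoride cleavage of both silyl ethers under buffered, non-basic conditions should leave the angelate, its (Z) geometry and the exocyclic alkene untouched and avoid a 1,3-acyl shift to O18.

**Compound list**
1 | (E)-geranylacetone, (5E)-6,10-dimethylundeca-5,9-dien-2-one | CC(C)=CCC/C(C)=C/CCC(C)=O | starting material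
2 | 2-[(3E)-4,8-dimethylnona-3,7-dien-1-yl]-2-methyl-1,3-dioxolane | CC(C)=CCC/C(C)=C/CCC1(C)OCCO1 | intermediate
3 | (2E,6E)-2,6-dimethyl-9-(2-methyl-1,3-dioxolan-2-yl)nona-2,6-dien-1-ol | OC/C(C)=C/CC/C(C)=C/CCC1(C)OCCO1 | intermediate
4 | (2E,6E)-2,6-dimethyl-9-(2-methyl-1,3-dioxolan-2-yl)nona-2,6-dien-1-yl propanoate | CCC(=O)OC/C(C)=C/CC/C(C)=C/CCC1(C)OCCO1 | intermediate
5 | boron ketene acetal of 4 (methyl cis to O–B; boron carries the (R,R)-bis-sulfonamide) | C/C=C(/OC/C(C)=C/CC/C(C)=C/CCC1(C)OCCO1)OB2N(S(=O)(=O)c3cc(cc(c3)C(F)(F)F)C(F)(F)F)[C@H](c3ccccc3)[C@@H](c3ccccc3)N2S(=O)(=O)c3cc(cc(c3)C(F)(F)F)C(F)(F)F | intermediate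
6 | (2R,3R,6E)-2,6-dimethyl-9-(2-methyl-1,3-dioxolan-2-yl)-3-(prop-1-en-2-yl)non-6-enoic acid | OC(=O)[C@H](C)[C@@H](CC/C(C)=C/CCC1(C)OCCO1)C(C)=C | intermediate
7 | N-acylimidazole of 6 | O=C(n1ccnc1)[C@H](C)[C@@H](CC/C(C)=C/CCC2(C)OCCO2)C(C)=C | intermediate
8 | methyl (4R,5R,8E)-4,8-dimethyl-11-(2-methyl-1,3-dioxolan-2-yl)-3-oxo-5-(prop-1-en-2-yl)undec-8-enoate | COC(=O)CC(=O)[C@H](C)[C@@H](CC/C(C)=C/CCC1(C)OCCO1)C(C)=C | intermediate
9 | methyl 13,13-(ethylenedioxy)-3-oxo-14,15,18-trinor-ent-labd-8(17)-ene-2-carboxylate (H5/C20 trans; C4 methyl and C2 ester equatorial, both epimerisable) | C=C1CC[C@H]2[C@@](C)(C[C@H](C(=O)OC)C(=O)[C@@H]2C)[C@@H]1CCC3(C)OCCO3 | intermediate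
10 | methyl 18-benzyloxy-13,13-(ethylenedioxy)-3-oxo-14,15-dinor-ent-labd-8(17)-ene-2-carboxylate (C4 methyl axial, CH2OBn equatorial) | C=C1CC[C@H]2[C@@](C)(C[C@H](C(=O)OC)C(=O)[C@]2(C)COCc3ccccc3)[C@@H]1CCC3(C)OCCO3 | intermediate
11 | 18-benzyloxy-13,13-(ethylenedioxy)-14,15-dinor-ent-labd-8(17)-en-3-one | C=C1CC[C@H]2[C@@](C)(CCC(=O)[C@]2(C)COCc3ccccc3)[C@@H]1CCC3(C)OCCO3 | intermediate
12 | 13,13-(ethylenedioxy)-14,15-dinor-ent-labd-8(17)-ene-3,18-diol (3-OH equatorial) | C=C1CC[C@H]2[C@@](C)(CC[C@@H](O)[C@]2(C)CO)[C@@H]1CCC3(C)OCCO3 | intermediate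
13 | 3,18-dihydroxy-14,15-dinor-ent-labd-8(17)-en-13-one | C=C1CC[C@H]2[C@@](C)(CC[C@@H](O)[C@]2(C)CO)[C@@H]1CCC(C)=O | intermediate
14 | ethyl 3,18-dihydroxy-ent-labda-8(17),13E-dien-15-oate | C=C1CC[C@H]2[C@@](C)(CC[C@@H](O)[C@]2(C)CO)[C@@H]1CC/C(C)=C/C(=O)OCC | intermediate
15 | ent-labda-8(17),13E-diene-3,15,18-triol, configured as 20 | C=C1CC[C@H]2[C@@](C)(CC[C@@H](O)[C@]2(C)CO)[C@@H]1CC/C(C)=C/CO | intermediate
16 | 15,18-bis(tert-butyldimethylsilyloxy)-ent-labda-8(17),13E-dien-3-ol | C=C1CC[C@H]2[C@@](C)(CC[C@@H](O)[C@]2(C)CO[Si](C)(C)C(C)(C)C)[C@@H]1CC/C(C)=C/CO[Si](C)(C)C(C)(C)C | intermediate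
17 | angelic acid, (Z)-2-methylbut-2-enoic acid | C/C=C(/C)C(=O)O | starting material
18 | angelic 2,4,6-trichlorobenzoic anhydride | C/C=C(/C)C(=O)OC(=O)c1c(Cl)cc(Cl)cc1Cl | intermediate
19 | 3-O-angeloyl-15,18-bis(tert-butyldimethylsilyloxy)-ent-labda-8(17),13E-diene | C=C1CC[C@H]2[C@@](C)(CC[C@@H](OC(=O)/C(C)=C\C)[C@]2(C)CO[Si](C)(C)C(C)(C)C)[C@@H]1CC/C(C)=C/CO[Si](C)(C)C(C)(C)C | intermediate
20 | (3R,4S,5S,9R,10S)-3-angeloyloxy-ent-labda-8(17),13E-diene-15,18-diol (CNP0118197.1) | C=C1CC[C@H]2[C@@](C)(CC[C@@H](OC(=O)/C(C)=C\C)[C@]2(C)CO)[C@@H]1CC/C(C)=C/CO | target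

Total step count: 14. Longest linear sequence: 14 steps (1 → 20); angelic acid 17 enters in step 13.

**Steps most likely to fail**

Step 6. The product is a more easily enolised β-keto ester than the starting material and may be re-oxidised at C2. The C10 radical may also be oxidised by copper before ring B closes, and hydrogen loss towards C7 would give the endocyclic alkene. The fallback sets out from 8 and blocks C2 with a removable substituent. Chlorination at C2 (N-chlorosuccinimide, K2CO3, CH2Cl2) should give methyl 2-chloro-4,8-dimethyl-11-(2-methyl-1,3-dioxolan-2-yl)-3-oxo-5-(prop-1-en-2-yl)undec-8-enoate F1. The same Mn(OAc)3/Cu(OAc)2 cascade, a known use of α-chloro β-keto esters, should then give the 2-chloro bicyclic keto ester F2, whose quaternary C2 can no longer be enolised or oxidised. Zinc dust with NH4Cl in MeOH/THF removes the chlorine and returns the route at 9.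

Step 4. Facial discrimination by the boron controller may be insufficient on this 2-methylallyl ester, or both ketene acetal geometries may form; because C4 is erased in step 7, the C5 epimer of 6 ends as the wrong enantiomer. The fallback sets out from 4 and replaces asymmetric induction by resolution. LiN(i-Pr)2 and Me3SiCl in THF/DMPU give the trimethylsilyl ketene acetal F3, whose Ireland–Claisen rearrangement and hydrolysis give the racemic syn acid F4. Coupling through the pivaloyl mixed anhydride with lithiated (S)-4-benzyl-1,3-oxazolidin-2-one gives two diastereomeric imides. Chromatography should deliver the imide of the (2R,3R) acid F5, and LiOH/H2O2 cleavage comes back to the route at 6.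

Step 7. Deprotonation at the tertiary C4 position may be incomplete, the hard chloromethyl ether may alkylate on oxygen, or attack may occur on the face syn to the C10 methyl. The fallback sets out from 9 and builds the C4 centre from a regiodefined ketone enolate instead of the dianion. Krapcho dealkoxycarbonylation (LiCl, H2O, DMSO, 150 °C) gives the 4-methyl ketone F6. Equilibrating silylation (Me3SiCl, NaI, Et3N, MeCN) should give the more substituted C3=C4 trimethylsilyl enol ether F7. MeLi releases the lithium enolate, which is trapped with monomeric formaldehyde at −78 °C, anti to the C10 methyl, to give the 18-hydroxy ketone F8. NaBH4 in MeOH then comes back to the route at 12, which is hydrolysed to 13 as in the second stage of step 9.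

**Further compounds**
F1 | step 6 | methyl 2-chloro-4,8-dimethyl-11-(2-methyl-1,3-dioxolan-2-yl)-3-oxo-5-(prop-1-en-2-yl)undec-8-enoate (4R,5R; C2 epimers) | COC(=O)C(Cl)C(=O)[C@H](C)[C@@H](CC/C(C)=C/CCC1(C)OCCO1)C(C)=C
F2 | step 6 | methyl 2-chloro-13,13-(ethylenedioxy)-3-oxo-14,15,18-trinor-ent-labd-8(17)-ene-2-carboxylate (C2 epimers) | C=C1CC[C@H]2[C@@](C)(CC(Cl)(C(=O)OC)C(=O)[C@@H]2C)[C@@H]1CCC3(C)OCCO3
F3 | step 4 | trimethylsilyl ketene acetal of 4 (methyl cis to O–Si) | C/C=C(/OC/C(C)=C/CC/C(C)=C/CCC1(C)OCCO1)O[Si](C)(C)C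
F4 | step 4 | racemic syn-2,6-dimethyl-9-(2-methyl-1,3-dioxolan-2-yl)-3-(prop-1-en-2-yl)non-6-enoic acid (both enantiomers) | OC(=O)[C@H](C)[C@@H](CC/C(C)=C/CCC1(C)OCCO1)C(C)=C.OC(=O)[C@@H](C)[C@H](CC/C(C)=C/CCC1(C)OCCO1)C(C)=C
F5 | step 4 | (S)-4-benzyl-3-acyl-1,3-oxazolidin-2-one of the (2R,3R) acid 6 | O=C1OC[C@H](Cc2ccccc2)N1C(=O)[C@H](C)[C@@H](CC/C(C)=C/CCC3(C)OCCO3)C(C)=C
F6 | step 7 | 13,13-(ethylenedioxy)-14,15,18-trinor-ent-labd-8(17)-en-3-one (C4 methyl equatorial) | C=C1CC[C@H]2[C@@](C)(CCC(=O)[C@@H]2C)[C@@H]1CCC3(C)OCCO3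
F7 | step 7 | 3-(trimethylsilyloxy)-13,13-(ethylenedioxy)-14,15,18-trinor-ent-labda-3,8(17)-diene | C=C1CC[C@H]2[C@@](C)(CCC(O[Si](C)(C)C)=C2C)[C@@H]1CCC3(C)OCCO3
F8 | step 7 | 18-hydroxy-13,13-(ethylenedioxy)-14,15-dinor-ent-labd-8(17)-en-3-one | C=C1CC[C@H]2[C@@](C)(CCC(=O)[C@]2(C)CO)[C@@H]1CCC3(C)OCCO3
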